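**Retrosynthetic overview**

1. The C7=C8 alkylidene is made last, by aldol addition and dehydration between a 2-chloro-4-silyloxycyclopentenone and methyl (Z)-7-oxohept-5-enoate (5Z from an alkyne semi-hydrogenation).
2. The cyclopentenone, the only ring of the target, is closed at C10=C11 by a one-pot [4+1] annulation. Lithiated diethyl chloromethylphosphonate (C10 with its chlorine) acylates a bicyclic acylal lactone at C9, the bicycle fragments to the C11 aldehyde and the C12 alkoxide, and an intramolecular Horner–Wadsworth–Emmons (HWE) olefination closes the ring.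
3. Enabling feature: in the ring the C9 ketone and the olefinic C11–H are 1,4-related through C8 and C12, so C10=C11 is the olefination bond of an acyl/formyl pair. C12 carries its oxygen next to C11, so the C9 carboxyl, the C11 aldehyde and the C12 oxygen can be held in one cis-fused γ-lactone/1,3-dioxolane bicycle, and C12 is quaternary and cannot epimerise.
4. C12 (R) comes from (S)-malic acid by alkylation of its pivalaldehyde dioxolanone (self-regeneration of the stereocentre) with (Z)-1-bromooct-2-ene.
5. Ring order: temporary dioxolanone (step 1), temporary γ-lactone (step 4), cyclopentenone (step 5, which destroys both temporary rings).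

Key step: step 5

Remark: positions are cited in prostanoid numbering of the target (C1 ester carbon; ring C8–C12 with C9 the ketone, C10 the chlorinated carbon, C11 the ring CH, C12 the carbinol carbon).

**Route**

Step 1
Reactants: 1 (S)-malic acid
Product: 2 (2S,4S)-2-tert-butyl-5-oxo-1,3-dioxolane-4-acetic acid (cis)
Conditions: t-BuCHO, TsOH·H2O (cat.), H2SO4 (cat.), pentane, reflux (Dean–Stark); recrystallisation
Reagents that add atoms: pivalaldehyde, CC(C)(C)C=O
Why: Acid-catalysed acetalisation of the α-hydroxy acid unit should give the five-membered dioxolanone, and the new acetal centre is set cis to the CH2CO2H group under thermodynamic control, the cis isomer being purified by crystallisation.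

Step 2
Reactants: 3 (Z)-oct-2-en-1-ol
Product: 4 (Z)-1-bromooct-2-ene
Conditions: CBr4, PPh3, CH2Cl2, 0 °C
Reagents that add atoms: carbon tetrabromide, BrC(Br)(Br)Br
Why: Appel reaction of a primary allylic alcohol, an SN2 displacement on the alkoxyphosphonium salt that should keep the Z geometry when run cold.

Step 3
Reactants: 2 (2S,4S)-2-tert-butyl-5-oxo-1,3-dioxolane-4-acetic acid; 4 (Z)-1-bromooct-2-ene
Product: 6 (2S,4S)-2-tert-butyl-4-[(2Z)-oct-2-en-1-yl]-5-oxo-1,3-dioxolane-4-acetic acid, via dilithium enolate carboxylate 5 (not isolated)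
Conditions: LiN(SiMe3)2 (2.2 equiv), THF, −78 °C; then 4, −78 → −20 °C; aq. HCl to pH 3
Reagents that add atoms: none
Why: Dioxolanone enolate alkylation (self-regeneration of stereocentres): the dianion 5 is planar at C12 and the tert-butyl group shields one face, so the allylic bromide should enter anti to it by SN2, replacing the former hydrogen with net retention and setting the quaternary C12 centre.

Step 4
Reactants: 6 (2S,4S)-2-tert-butyl-4-[(2Z)-oct-2-en-1-yl]-5-oxo-1,3-dioxolane-4-acetic acid
Product: 8 (2S,3aR,6aS)-2-tert-butyl-6a-[(2Z)-oct-2-en-1-yl]tetrahydrofuro[2,3-d][1,3]dioxol-5-one (cis-fused acylal lactone), via lactol acid 7 (not isolated)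
Conditions: i-Bu2AlH (2.2 equiv), CH2Cl2, −78 °C; aq. tartaric acid; then camphorsulfonic acid (cat.), 4 Å MS, CH2Cl2, rt
Reagents that add atoms: none
Why: Partial hydride reduction of the activated dioxolanone carbonyl to the lactol, while the acid is held as an unreactive aluminium carboxylate, followed by acid-catalysed lactonisation through the C11 oxocarbenium ion, in which the new acetal centre C11 is set because only the cis-fused bicycle can close.

Step 5
Reactants: 8 (2S,3aR,6aS)-2-tert-butyl-6a-[(2Z)-oct-2-en-1-yl]tetrahydrofuro[2,3-d][1,3]dioxol-5-one; 9 diethyl (chloromethyl)phosphonate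
Product: 12 (4S)-2-chloro-4-hydroxy-4-[(2Z)-oct-2-en-1-yl]cyclopent-2-en-1-one, via lithiated phosphonate 10 (not isolated), via open-chain formyl ketophosphonate dianion 11 (not isolated)
Conditions: 9 (2.2 equiv), n-BuLi (2.2 equiv), THF, −78 °C; then 8, −78 → 23 °C; AcOH
Reagents that add atoms: none
Why: Proposed new method: the carbanion 10 should add to the lactone carbonyl (C9) of 8, and collapse of the tetrahedral adduct expels the acylal oxygen as a hemiacetal alkoxide that fragments twice, unveiling the C11 aldehyde and the C12 alkoxide with loss of pivalaldehyde, after which the α-chloro-β-ketophosphonate carbanion of 11 adds to the freshly released aldehyde and the oxaphosphetane eliminates lithium diethyl phosphate to give C10=C11 (HWE olefination). The closest known reaction types are the phosphonate annulation of enol lactones to cyclic enones and the stepwise lactone → β-ketophosphonate → oxidation → intramolecular HWE route to cyclopentenones; new is an acylal lactone that releases its aldehyde in the same flask, combined with the α-chloro reagent that delivers C10 with its chlorine. The cyclopentenone closes in the 5-(enolendo)-exo-trig mode, the same mode by which 1,4-dicarbonyl compounds close to cyclopentenones in aldol and HWE chemistry. No stereocentre is created: C12 is quaternary and not enolisable, so its configuration from step 3 is carried over, and the geometry of the new olefin is fixed by the ring. The step needs chemoselective attack at C9, which the bicycle secures because no aldehyde exists until acylation has occurred, and it needs ring closure to outrun olefination of the expelled pivalaldehyde, which the five-membered proximity and the bulk of the tert-butyl group should secure. The second equivalent of 10 serves only as base and returns as 9 at the quench.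

Step 6
Reactants: 12 (4S)-2-chloro-4-hydroxy-4-[(2Z)-oct-2-en-1-yl]cyclopent-2-en-1-one
Product: 13 (4S)-2-chloro-4-[(2Z)-oct-2-en-1-yl]-4-(trimethylsilyloxy)cyclopent-2-en-1-one
Conditions: 1-(trimethylsilyl)imidazole, CH2Cl2, rt
Reagents that add atoms: 1-(trimethylsilyl)imidazole, C[Si](C)(C)n1ccnc1
Why: Silylation of the tertiary alcohol with a mild, base-free silyl donor that should leave the chloroenone untouched.

Step 7
Reactants: 14 hex-5-ynoic acid
Product: 16 7-hydroxyhept-5-ynoic acid, via magnesium acetylide carboxylate 15 (not isolated)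
Conditions: EtMgBr (2.2 equiv), THF, 0 → 45 °C; (CH2O)n, 45 °C; aq. HCl
Reagents that add atoms: formaldehyde (as paraformaldehyde), C=O
Why: Double deprotonation to the carboxylate and magnesium acetylide followed by addition of the acetylide to formaldehyde, a standard hydroxymethylation of a terminal alkyne.

Step 8
Reactants: 16 7-hydroxyhept-5-ynoic acid
Product: 17 methyl 7-hydroxyhept-5-ynoate
Conditions: MeOH, H2SO4 (cat.), rt
Reagents that add atoms: methanol, CO
Why: Fischer esterification in excess methanol, under which the propargylic alcohol is inert.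

Step 9
Reactants: 17 methyl 7-hydroxyhept-5-ynoate
Product: 18 methyl (Z)-7-hydroxyhept-5-enoate
Conditions: H2 (1 atm), Pd/CaCO3 poisoned with Pb(OAc)2, quinoline, EtOAc, rt
Reagents that add atoms: none
Why: Lindlar semi-hydrogenation, in which syn delivery of hydrogen on the poisoned palladium surface should give the Z olefin (C5=C6) and stop at the alkene.

Step 10
Reactants: 18 methyl (Z)-7-hydroxyhept-5-enoate
Product: 19 methyl (Z)-7-oxohept-5-enoate
Conditions: Dess–Martin periodinane, pyridine, CH2Cl2, 0 °C; used at once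
Reagents that add atoms: none
Why: Dess–Martin oxidation of the allylic alcohol under buffered conditions, which should keep the Z geometry of the labile enal if it is used directly.

Step 11
Reactants: 13 (4S)-2-chloro-4-[(2Z)-oct-2-en-1-yl]-4-(trimethylsilyloxy)cyclopent-2-en-1-one; 19 methyl (Z)-7-oxohept-5-enoate
Product: 21 methyl (5Z)-7-[(5S)-3-chloro-5-[(2Z)-oct-2-en-1-yl]-2-oxo-5-(trimethylsilyloxy)cyclopent-3-en-1-yl]-7-hydroxyhept-5-enoate (mixture of diastereomers at C7 and C8), via lithium enolate 20 (not isolated)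
Conditions: LiN(i-Pr)2 (1.1 equiv), THF, −78 °C; then 19, −78 °C; AcOH
Reagents that add atoms: none
Why: Directed aldol addition: deprotonation can occur only at C8 (C12 is quaternary, C10 and C11 are sp2) and the lithium enolate should add 1,2 to the enal at −78 °C, the two new centres (C7, C8) being uncontrolled and both removed in step 12.

Step 12
Reactants: 21 methyl (5Z)-7-[(5S)-3-chloro-5-[(2Z)-oct-2-en-1-yl]-2-oxo-5-(trimethylsilyloxy)cyclopent-3-en-1-yl]-7-hydroxyhept-5-enoate
Product: 23 methyl (5Z,7E,12R,14Z)-10-chloro-9-oxo-12-(trimethylsilyloxy)prosta-5,7,10,14-tetraen-1-oate, via mesylate 22 (not isolated)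
Conditions: MsCl, Et3N, CH2Cl2, −20 °C → rt
Reagents that add atoms: none
Why: Aldol dehydration by mesylation of the secondary alcohol and E1cB elimination through the C8 enolate, which should give mainly the 7E alkylidene with the diene chain pointing away from the C9 carbonyl oxygen, any 7Z isomer being removed by chromatography.

Step 13
Reactants: 23 methyl (5Z,7E,12R,14Z)-10-chloro-9-oxo-12-(trimethylsilyloxy)prosta-5,7,10,14-tetraen-1-oate
Product: 24 chlorovulone I, methyl (5Z,7E,12R,14Z)-10-chloro-12-hydroxy-9-oxoprosta-5,7,10,14-tetraen-1-oate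
Conditions: AcOH/THF/H2O (3:1:1), rt
Reagents that add atoms: none
Why: Mild acidic hydrolysis of the tertiary trimethylsilyl ether, under which the methyl ester, the vinyl chloride and the cross-conjugated dienone should be stable.

**Compound list**

1 | (S)-malic acid | OC(=O)C[C@H](O)C(=O)O | starting material
2 | (2S,4S)-2-tert-butyl-5-oxo-1,3-dioxolane-4-acetic acid | OC(=O)C[C@@H]1O[C@H](C(C)(C)C)OC1=O | intermediate
3 | (Z)-oct-2-en-1-ol | CCCCC/C=C\CO | starting material
4 | (Z)-1-bromooct-2-ene | CCCCC/C=C\CBr | intermediate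
5 | dilithium enolate carboxylate of 2 | [Li+].[Li+].[O-]C(=O)CC1=C([O-])O[C@@H](C(C)(C)C)O1 | intermediate
6 | (2S,4S)-2-tert-butyl-4-[(2Z)-oct-2-en-1-yl]-5-oxo-1,3-dioxolane-4-acetic acid | OC(=O)C[C@]1(C/C=C\CCCCC)O[C@H](C(C)(C)C)OC1=O | intermediate
7 | 2-[(2S,4S,5RS)-2-tert-butyl-5-hydroxy-4-[(2Z)-oct-2-en-1-yl]-1,3-dioxolan-4-yl]acetic acid (lactol acid) | OC(=O)C[C@]1(C/C=C\CCCCC)O[C@H](C(C)(C)C)OC1O | intermediate
8 | (2S,3aR,6aS)-2-tert-butyl-6a-[(2Z)-oct-2-en-1-yl]tetrahydrofuro[2,3-d][1,3]dioxol-5-one (cis-fused γ-lactone/1,3-dioxolane acylal; the acetal configuration at C2 is carried from 2 and is of no consequence) | O=C1C[C@]2(C/C=C\CCCCC)O[C@H](C(C)(C)C)O[C@@H]2O1 | intermediate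
9 | diethyl (chloromethyl)phosphonate | CCOP(=O)(CCl)OCC | starting material
10 | diethyl [chloro(lithio)methyl]phosphonate | [Li]C(Cl)P(=O)(OCC)OCC | intermediate
11 | dilithium salt of diethyl [(4S,6Z)-1-chloro-4-formyl-4-hydroxy-2-oxododec-6-en-1-yl]phosphonate (C10 enolate, C12 alkoxide) | [Li+].[Li+].CCOP(=O)(OCC)C(Cl)=C([O-])C[C@]([O-])(C=O)C/C=C\CCCCC | intermediate
12 | (4S)-2-chloro-4-hydroxy-4-[(2Z)-oct-2-en-1-yl]cyclopent-2-en-1-one | CCCCC/C=C\C[C@@]1(O)C=C(Cl)C(=O)C1 | intermediate
13 | (4S)-2-chloro-4-[(2Z)-oct-2-en-1-yl]-4-(trimethylsilyloxy)cyclopent-2-en-1-one | CCCCC/C=C\C[C@@]1(O[Si](C)(C)C)C=C(Cl)C(=O)C1 | intermediate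
14 | hex-5-ynoic acid | C#CCCCC(=O)O | starting material
15 | bis(bromomagnesium) acetylide carboxylate of 14 | Br[Mg]C#CCCCC(=O)O[Mg]Br | intermediate
16 | 7-hydroxyhept-5-ynoic acid | OCC#CCCCC(=O)O | intermediate
17 | methyl 7-hydroxyhept-5-ynoate | COC(=O)CCCC#CCO | intermediate
18 | methyl (Z)-7-hydroxyhept-5-enoate | COC(=O)CCC/C=C\CO | intermediate
19 | methyl (Z)-7-oxohept-5-enoate | COC(=O)CCC/C=C\C=O | intermediate
20 | lithium enolate of 13 (C8=C9 enolate) | [Li+].CCCCC/C=C\C[C@@]1(O[Si](C)(C)C)C=C(Cl)C([O-])=C1 | intermediate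
21 | methyl (5Z)-7-[(5S)-3-chloro-5-[(2Z)-oct-2-en-1-yl]-2-oxo-5-(trimethylsilyloxy)cyclopent-3-en-1-yl]-7-hydroxyhept-5-enoate (diastereomer mixture at C7 and C8) | CCCCC/C=C\C[C@@]1(O[Si](C)(C)C)C=C(Cl)C(=O)C1C(O)/C=C\CCCC(=O)OC | intermediate
22 | C7 methanesulfonate of 21 | CCCCC/C=C\C[C@@]1(O[Si](C)(C)C)C=C(Cl)C(=O)C1C(OS(C)(=O)=O)/C=C\CCCC(=O)OC | intermediate
23 | methyl (5Z,7E,12R,14Z)-10-chloro-9-oxo-12-(trimethylsilyloxy)prosta-5,7,10,14-tetraen-1-oate | CCCCC/C=C\C[C@@]1(O[Si](C)(C)C)C=C(Cl)C(=O)/C1=C/C=C\CCCC(=O)OC | intermediate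
24 | chlorovulone I, methyl (5Z,7E,12R,14Z)-10-chloro-12-hydroxy-9-oxoprosta-5,7,10,14-tetraen-1-oate | CCCCC/C=C\C[C@@]1(O)C=C(Cl)C(=O)/C1=C/C=C\CCCC(=O)OC | target

**Step count and risks**

Total steps: 13. Longest linear sequence: 8 steps (1, 3, 4, 5, 6, 11, 12, 13).

Steps most likely to fail:

1. Step 5 (proposed new method). The basic reagent may enolise the lactone and trigger β-elimination of the dioxolane oxygen. The fragmentation may run out of sequence, so that free reagent meets the free aldehyde. The phosphonate carbanion may olefinate the expelled pivalaldehyde instead of closing the ring. The fallback uses known chemistry only, sets out from 8 and comes back at 12. Acid-catalysed methanolysis of 8 (camphorsulfonic acid, MeOH) should open the acylal lactone to methyl 2-[(2S,4S,5RS)-2-tert-butyl-5-methoxy-4-[(2Z)-oct-2-en-1-yl]-1,3-dioxolan-4-yl]acetate F1. Acylation of 10 (2.2 equiv, THF, −78 °C) by this plain methyl ester gives diethyl {1-chloro-3-[(2S,4S,5RS)-2-tert-butyl-5-methoxy-4-[(2Z)-oct-2-en-1-yl]-1,3-dioxolan-4-yl]-2-oxopropyl}phosphonate F2. Aqueous trifluoroacetic acid hydrolyses both acetals to diethyl [(4S,6Z)-1-chloro-4-formyl-4-hydroxy-2-oxododec-6-en-1-yl]phosphonate F3, and LiCl/i-Pr2NEt in MeCN (Masamune–Roush conditions) closes F3 to 12 by an ordinary intramolecular HWE reaction.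

2. Step 4. Reduction may run past the lactol stage or attack the carboxylate, and the pivalaldehyde acetal may be lost by hydrolysis during work-up. The fallback sets out from 6 and comes back at 13; it reaches the aldehyde level at C11 by full reduction and re-oxidation and replaces the one-pot annulation by the stepwise lactone route. LiBH4 (THF, 0 °C) reduces the dioxolanone of 6 completely and acid work-up lactonises to (4S)-4-hydroxy-4-[(2Z)-oct-2-en-1-yl]dihydrofuran-2(3H)-one F4. 1-(Trimethylsilyl)imidazole gives (4S)-4-[(2Z)-oct-2-en-1-yl]-4-(trimethylsilyloxy)dihydrofuran-2(3H)-one F5. Addition of 10 opens the lactone to diethyl [(4S,6Z)-1-chloro-4-(hydroxymethyl)-2-oxo-4-(trimethylsilyloxy)dodec-6-en-1-yl]phosphonate F6. Dess–Martin oxidation gives diethyl [(4S,6Z)-1-chloro-4-formyl-2-oxo-4-(trimethylsilyloxy)dodec-6-en-1-yl]phosphonate F7, which LiCl/i-Pr2NEt closes to 13.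

3. Step 12. The C5 olefin may isomerise from Z to E through the extended enolate during the base-mediated elimination, and E/Z control at C7 may be poor. The fallback sets out from 13 (with 17) and comes back at 23; it carries the C5–C6 unit through the elimination as an alkyne, which cannot isomerise. Dess–Martin oxidation of 17 gives methyl 7-oxohept-5-ynoate F8. Aldol addition of enolate 20 to F8 gives methyl 7-[(5S)-3-chloro-5-[(2Z)-oct-2-en-1-yl]-2-oxo-5-(trimethylsilyloxy)cyclopent-3-en-1-yl]-7-hydroxyhept-5-ynoate F9. MsCl/Et3N converts it to its C7 methanesulfonate F10, which eliminates to methyl (7E,12R,14Z)-10-chloro-9-oxo-12-(trimethylsilyloxy)prosta-7,10,14-trien-5-yn-1-oate F11, the C7 isomers being separated at this stage. Semi-hydrogenation over Pd/CaCO3 poisoned with Pb(OAc)2 with quinoline then sets 5Z and gives 23.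

**Further compounds**

F1 | step 5 | methyl 2-[(2S,4S,5RS)-2-tert-butyl-5-methoxy-4-[(2Z)-oct-2-en-1-yl]-1,3-dioxolan-4-yl]acetate | COC(=O)C[C@]1(C/C=C\CCCCC)O[C@H](C(C)(C)C)OC1OC
F2 | step 5 | diethyl {1-chloro-3-[(2S,4S,5RS)-2-tert-butyl-5-methoxy-4-[(2Z)-oct-2-en-1-yl]-1,3-dioxolan-4-yl]-2-oxopropyl}phosphonate | CCOP(=O)(OCC)C(Cl)C(=O)C[C@]1(C/C=C\CCCCC)O[C@H](C(C)(C)C)OC1OC
F3 | step 5 | diethyl [(4S,6Z)-1-chloro-4-formyl-4-hydroxy-2-oxododec-6-en-1-yl]phosphonate | CCOP(=O)(OCC)C(Cl)C(=O)C[C@](O)(C=O)C/C=C\CCCCC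
F4 | step 4 | (4S)-4-hydroxy-4-[(2Z)-oct-2-en-1-yl]dihydrofuran-2(3H)-one | O=C1C[C@@](O)(C/C=C\CCCCC)CO1
F5 | step 4 | (4S)-4-[(2Z)-oct-2-en-1-yl]-4-(trimethylsilyloxy)dihydrofuran-2(3H)-one | O=C1C[C@@](O[Si](C)(C)C)(C/C=C\CCCCC)CO1
F6 | step 4 | diethyl [(4S,6Z)-1-chloro-4-(hydroxymethyl)-2-oxo-4-(trimethylsilyloxy)dodec-6-en-1-yl]phosphonate | CCOP(=O)(OCC)C(Cl)C(=O)C[C@@](O[Si](C)(C)C)(C/C=C\CCCCC)CO
F7 | step 4 | diethyl [(4S,6Z)-1-chloro-4-formyl-2-oxo-4-(trimethylsilyloxy)dodec-6-en-1-yl]phosphonate | CCOP(=O)(OCC)C(Cl)C(=O)C[C@@](O[Si](C)(C)C)(C/C=C\CCCCC)C=O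
F8 | step 12 | methyl 7-oxohept-5-ynoate | COC(=O)CCCC#CC=O
F9 | step 12 | methyl 7-[(5S)-3-chloro-5-[(2Z)-oct-2-en-1-yl]-2-oxo-5-(trimethylsilyloxy)cyclopent-3-en-1-yl]-7-hydroxyhept-5-ynoate | CCCCC/C=C\C[C@@]1(O[Si](C)(C)C)C=C(Cl)C(=O)C1C(O)C#CCCCC(=O)OC
F10 | step 12 | C7 methanesulfonate of F9 | CCCCC/C=C\C[C@@]1(O[Si](C)(C)C)C=C(Cl)C(=O)C1C(OS(C)(=O)=O)C#CCCCC(=O)OC
F11 | step 12 | methyl (7E,12R,14Z)-10-chloro-9-oxo-12-(trimethylsilyloxy)prosta-7,10,14-trien-5-yn-1-oate | CCCCC/C=C\C[C@@]1(O[Si](C)(C)C)C=C(Cl)C(=O)/C1=C/C#CCCCC(=O)OC
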